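## Remarks and conventions

- Abbreviations: TIPS = triisopropylsilyl, TBS = tert-butyldimethylsilyl, Ar = 3-methoxy-4-(triisopropylsilyloxy)phenyl, DBF = (2R,3R)-3-(TBS-oxymethyl)-7-methoxy-2-Ar-2,3-dihydrobenzofuran-5-yl.
- Numbering: the oxolane is numbered as in the target (O1, C2 aryl, C3, C4 oxygenated, C5 arylmethyl), so the ring ketones are called oxolan-4-ones; by lowest locants they would be oxolan-3-ones. Primed locants refer to the dihydrobenzofuran.
- Correction of a descriptor: with the geometry the target requires, the insertion product 9 is the (2R,3S) ester. C3' becomes R only after reduction, because CH2OH ranks below C2' whereas CO2Me ranks above it; nothing changes in space.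
- Assumption on the catalyst: for 2-(benzyloxy)aryl diazoacetates the S-configured phthalimido-carboxylate dirhodium catalysts are taken to give the (2R,3S) cis esters, so the S-configured catalyst is used here; should the sense prove opposite, the mirror-image catalyst is used and nothing else changes.

## Structural features

The target is a fully substituted oxolane (ring A: O1, C2–C5). It carries at C2 a 2,3-dihydrobenzofuran (ring B fused to arene ring C), bound through the arene carbon C5', and at C5 a 4-hydroxy-3-methoxybenzyl group. Ring A has four contiguous stereocentres, C2 (aryl), C3 (CH2OH), C4 (OH) and C5 (CH2Ar), all S. The C2 and C5 substituents are cis, the C3 arm is trans to both neighbours, and the C4 hydroxyl is cis to the C5 benzyl group. Ring B has two further adjacent stereocentres, C2' (4-hydroxy-3-methoxyphenyl) and C3' (CH2OH), both R and cis. The arene separates them from the ring A centres, so each array must be set in absolute terms. The fragile points are the two benzylic C–O bonds para to oxygen donors (C2'–O1' and C2–O1). They can ionise under acid and, once the phenols are free, open through quinone methides under base. The real difficulty is the cis C2'/C3' pair: it is the less stable arrangement, equilibration or oxidative phenol coupling lead to trans, and a carbonyl group at C3' makes it epimerisable. The key step exploits the fact that C2' sits on the ring oxygen O1' and C3' on the arene carbon C3a'. C2' can therefore enter as the OCH2 carbon of a benzyl aryl ether and C3' as a carbene carbon on the same arene; insertion into the C2'–H bond then forms C2'–C3', closes ring B and sets both centres at once.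

## Logic of the disconnections

**27 to 26.** Only O–Si bonds are cut first: the two phenols and the C3' hydroxymethyl oxygen of 27 go back to the two TIPS aryl ethers and the TBS ether of 26. The gain is that every earlier step runs without free phenols, whose para-hydroxybenzylic ethers would open. The forward step must remove all three silyl groups in one operation with fluoride that is buffered.

**26 to 25 to 23.** The C4–H bond and then the C3–CH2OH bond of ring A are cut. Removing the hydride gives the ketone of 25, whose free hydroxymethyl group can steer hydride to its own face. Removing the hydroxymethyl group gives 23, which keeps only the C2 and C5 centres. Two of the four ring A centres thus become consequences of the other two. The forward steps need enolisation of 23 toward C3 and not C5, attack of formaldehyde anti to the C2 aryl group, and internal hydride delivery to C4.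

**23 to 22 to 21 to 13 + 19.** The C2–C3 bond of 23 is cut, which leads to the enol acetal 22. Exchange of its methylidene for a carbonyl oxygen gives 21, and cutting both acetal C–O bonds at C2 divides 21 into 13 and 19. This is the cut in ring A that separates the two aryl-bearing halves and leaves C5 as a stereocentre carried in from 19. The forward rearrangement must ionise the acetal and not the C2'–O1' bond, and must close the ring with C2 cis to C5.

**19 to 18 to 15 + 16, and 15 to 14.** The bond between the benzylic carbon and the arene of 19 is cut, giving the aryl nucleophile from 15 and the three-carbon electrophile 16, which already holds the stereocentre. The gain is a two-fragment assembly with no asymmetric step. The forward step demands attack at the unsubstituted epoxide carbon with the ester left intact, and the later hydrolysis must spare the aryl silyl ether.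

**13 to 11 to 10 to 9.** The C5'–CHO bond is cut to the C5'–Br bond, and the silyl ether and alcohol are traced back to the methyl ester of 9. Bromine is inert in the carbenoid step and serves later as the site of the aryllithium. The demand is a non-basic, cold hydride reduction so that the cis ester does not epimerise before its carbonyl is gone.

**9 to 8.** The C2'–C3' bond is cut and ring B is opened, which removes both ring B stereocentres and leaves an acyclic diazo ester with a benzyl ether. This is the strategic cut, because the cis pair is then made kinetically in the bond-forming event itself. The forward step demands a chiral catalyst that controls the absolute and relative configuration, and a substrate in which no other C–H bond is within reach.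

**8 to 7 to 6 to 5.** The C=N2 unit goes back to the CH2 of the arylacetate 7. The ester carbon of 7 is cut off through the enol ether 6 to the aldehyde 5, a one-carbon homologation. The demand is an oxidation of 6 that stops at the ester and leaves the electron-rich benzyl ether alone.

**5 to 3 + 4, and 3 to 2 to 1.** The benzylic C–O bond of 5 is cut to the phenol 4 and the alcohol 3, which comes from 1 by silylation and reduction. Base-free ether formation is required so that the aryl silyl ether stays in place.

## Other disconnections considered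

**Alternative 1:** The cut is the C2–C3 bond of ring A, with the two carbons held beforehand in a 4-methylidene-1,3-dioxolane. In the forward step Me2AlCl ionises the acetal at the bond to the enol oxygen, and the aluminium enolate recombines through carbon with the aryl-stabilised oxocarbenium ion. The product A1 is the 2,5-cis oxolan-4-one; it is the same structure as 23 and is formed from 22 in step 16 of the chosen plan.
- In its favour: it unites the two halves of the molecule, takes C5 from an α-hydroxy acid, sets C2 relative to C5, and leaves a ketone from which C3 and C4 can be reached.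
- Against it here: the closure is of the 5-(enolendo)-endo-trig kind, which is stereoelectronically awkward; a Lewis acid meets the ionisable C2'–O1' bond; and two ring A centres remain to be made afterwards.
- Comparison: both steps build one ring and one C–C bond. The insertion sets two stereocentres under catalyst control, the rearrangement one under substrate control. On convergence the rearrangement is the better step, since it joins fragments while the insertion is intramolecular in a linear sequence. On step economy the two are equal, because a plan headed by A1 still has to obtain the cis-dihydrobenzofuran aldehyde by other means. The two are complementary; the insertion is ranked first because the cis C2'/C3' pair is the harder problem.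

**Alternative 2:** The cut is O1–C5, with the C5 arylmethyl group pared back to an iodomethyl group. The precursor is the open-chain 1-aryl-2-(silyloxymethyl)pent-4-ene-1,3-diol A3. In the forward step I2 with NaHCO3 forms an iodonium ion on the terminal alkene and the benzylic hydroxyl closes ring A in a 5-exo-trig manner to give A2. The allylic C4 hydroxyl is expected to place the iodomethyl group cis to itself.
- In its favour: the conditions are mild and weakly basic, which suits the acid-sensitive ring B. C3 and C4 already have their final oxidation level, so no later hydroxymethylation or reduction is needed; on these two points it is the better of the two ways to ring A.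
- Against it here: A3 needs three contiguous acyclic stereocentres before the ring exists. After the closure the aryl group must still replace a primary iodide that is β to the ring oxygen; metalation at that carbon invites β-alkoxy elimination and ring opening, and direct displacement by an arylcopper reagent at a β-branched centre is slow.
- Comparison: A2 gains one ring, one C–O bond and one stereocentre under substrate control, but no C–C bond; the insertion gains a C–C bond and two stereocentres. Mechanistically the iodonium closure is equal in reliability to the insertion. In step count it is not shorter once the aldol, vinyl addition, protecting-group and arylation steps are counted. It leaves the cis C2'/C3' pair unsolved.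

**Alternative 3:** The cuts are O1–C5 and C5–C6. The precursor is the diazoketone A5, in which the C2 oxygen carries the arylmethyl group as an ether. In the forward step Cu(hfacac)2, copper bis(hexafluoroacetylacetonate), generates a copper carbenoid at C5. The ether oxygen captures it to form a five-membered oxonium ylide, and a 1,2-shift moves the arylmethyl group from oxygen to C5 to give A4.
- In its favour: one step forms the ring, the O1–C5 and C5–C6 bonds, and delivers the C5 side chain without a separate hydroxy-acid fragment. C3 is already substituted. In bond economy for ring A it is the better of the two plans.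
- Against it here: the 1,2-shift proceeds through a radical pair, so the C5 configuration relative to C2 is weakly controlled and escape products are expected. A 1,4-shift to the enolate oxygen competes, as does migration of the ring carbon C2, which is also benzylic. C3 is α to the diazoketone carbonyl and can epimerise, and the diazoketone requires diazomethane.
- Comparison: A4 gains one ring and two bonds but only one stereocentre, under weak control; the insertion gains one bond and two stereocentres under catalyst control. It could save two or three steps in ring A, so on step economy it is the better alternative, but at the price of the least predictable stereochemistry. It also leaves the cis C2'/C3' pair to another method.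

Key step: step 7

## Route

Step 1
Reactants: 1 vanillin
Product: 2 3-methoxy-4-(triisopropylsilyloxy)benzaldehyde
Conditions: i-Pr3SiCl, imidazole, DMF, rt
Reagents that add atoms: triisopropylsilyl chloride, CC(C)[Si](Cl)(C(C)C)C(C)C
Why: Silylation of a phenol; the TIPS aryl ether is chosen because it resists the bases used later far better than a smaller silyl ether.

Step 2
Reactants: 2 3-methoxy-4-(triisopropylsilyloxy)benzaldehyde
Product: 3 [3-methoxy-4-(triisopropylsilyloxy)phenyl]methanol
Conditions: NaBH4, MeOH/THF, 0 °C
Reagents that add atoms: none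
Why: Borohydride reduction of an aromatic aldehyde; the silyl ether is stable to the brief, cold, weakly basic medium.

Step 3
Reactants: 3 [3-methoxy-4-(triisopropylsilyloxy)phenyl]methanol; 4 5-bromo-2-hydroxy-3-methoxybenzaldehyde
Product: 5 5-bromo-3-methoxy-2-(ArCH2O)benzaldehyde
Conditions: PPh3, DIAD, THF, 0 °C to rt
Reagents that add atoms: none
Why: Mitsunobu etherification; the phenol of 4 is acidified by the ortho formyl and para bromo groups and the primary benzylic alcohol is activated as its alkoxyphosphonium ion. No base is present and no labile benzylic halide has to be handled.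

Step 4
Reactants: 5 5-bromo-3-methoxy-2-(ArCH2O)benzaldehyde
Product: 6 5-bromo-1-methoxy-3-(2-methoxyethenyl)-2-(ArCH2O)benzene (E/Z mixture)
Conditions: Ph3P(CH2OMe)Cl, NaN(SiMe3)2, THF, 0 °C; then 5, 0 °C to rt
Reagents that add atoms: (methoxymethyl)triphenylphosphonium chloride, COC[P+](c1ccccc1)(c1ccccc1)c1ccccc1.[Cl-]
Why: Wittig methoxymethylenation of an aryl aldehyde; the alkene geometry is irrelevant because both isomers are oxidised to the same ester.

Step 5
Reactants: 6 5-bromo-1-methoxy-3-(2-methoxyethenyl)-2-(ArCH2O)benzene
Product: 7 methyl 2-[5-bromo-3-methoxy-2-(ArCH2O)phenyl]acetate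
Conditions: (C5H5NH)[CrO3Cl] (pyridinium chlorochromate, 2.5 equiv), 4 Å MS, CH2Cl2, rt
Reagents that add atoms: pyridinium chlorochromate, [O-][Cr](=O)(=O)Cl.c1cc[nH+]cc1
Why: Chlorochromate oxidation of an aldehyde-derived enol ether to the ester: protonation at the benzylic carbon gives an oxocarbenium ion, chromate adds at the oxygen-bearing carbon, and the resulting hemiacetal chromate ester is oxidised like an alcohol. This completes the one-carbon homologation in two steps without aqueous acid.

Step 6
Reactants: 7 methyl 2-[5-bromo-3-methoxy-2-(ArCH2O)phenyl]acetate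
Product: 8 methyl 2-diazo-2-[5-bromo-3-methoxy-2-(ArCH2O)phenyl]acetate
Conditions: p-ABSA, DBU, MeCN, 0 °C to rt
Reagents that add atoms: 4-acetamidobenzenesulfonyl azide, CC(=O)Nc1ccc(cc1)S(=O)(=O)N=[N+]=[N-]
Why: Regitz diazo transfer to an arylacetate, whose benzylic ester CH2 is acidic enough for DBU; aryldiazoacetates of this kind are stable enough to purify.

Step 7
Reactants: 8 methyl 2-diazo-2-[5-bromo-3-methoxy-2-(ArCH2O)phenyl]acetate
Product: 9 methyl (2R,3S)-5-bromo-7-methoxy-2-Ar-2,3-dihydrobenzofuran-3-carboxylate (2,3-cis)
Conditions: Rh2(S-PTTL)4, dirhodium tetrakis[N-phthaloyl-(S)-tert-leucinate] (1 mol %), toluene, −78 °C, slow addition of 8; filtration through silica without base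
Reagents that add atoms: none
Why: Rh2(S-PTTL)4, a dimer of divalent rhodium, attacks the diazo carbon of 8, dinitrogen leaves, and a rhodium-bound carbene at the future C3' results that is electrophilic but moderated by the aryl donor and the ester acceptor. The C–H bond of the OCH2Ar group lies 1,5 to this carbon; its electron pair, raised in energy by O1' and by the silyloxyaryl ring, is donated into the empty carbene orbital in a concerted, asynchronous three-centre transition state, so that C2'–C3' forms as hydrogen passes to C3' and the catalyst is released. The closest known reaction type is the dirhodium-carboxylate-catalysed enantioselective intramolecular C–H insertion of methyl 2-(benzyloxy)aryldiazoacetates, which gives cis-2-aryl-2,3-dihydrobenzofuran-3-carboxylates. Ring B closes by 1,5 C–H insertion through a five-membered cyclic transition state (C3', C3a', C7a', O1', C2'), not by a nucleophilic closure. Both new stereocentres arise in this single event: their cis relation is kinetic, because the C2' aryl group turns away from the carboxylate wall of the catalyst and ends on the side of the ester, and their absolute sense, (2R,3S) for the ester, is fixed by the chiral pocket of the four phthalimido-tert-leucinate ligands. The step needs site selectivity, which the substrate secures because the only C–H bond within five-ring reach is the oxygen-activated benzylic one; the methoxy groups cannot reach, a four-membered oxonium ylide is strained, and bromine and the silyl ether are inert. It also needs the absence of base, which the neutral medium at −78 °C and the base-free work-up provide, so that the cis ester does not epimerise.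

Step 8
Reactants: 9 methyl (2R,3S)-5-bromo-7-methoxy-2-Ar-2,3-dihydrobenzofuran-3-carboxylate
Product: 10 [(2R,3R)-5-bromo-7-methoxy-2-Ar-2,3-dihydrobenzofuran-3-yl]methanol (2,3-cis)
Conditions: i-Bu2AlH (3 equiv), CH2Cl2, −78 to −40 °C; aq. KNaC4H4O6
Reagents that add atoms: none
Why: Aluminium hydride reduction of an ester to the primary alcohol; the reagent is a Lewis acid and not a base, and the intermediate aldehyde is reduced faster than it can enolise, so the cis relation is kept. C3' stops being epimerisable here.

Step 9
Reactants: 10 [(2R,3R)-5-bromo-7-methoxy-2-Ar-2,3-dihydrobenzofuran-3-yl]methanol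
Product: 11 (2R,3R)-5-bromo-3-(TBS-oxymethyl)-7-methoxy-2-Ar-2,3-dihydrobenzofuran
Conditions: t-BuMe2SiCl, imidazole, DMF, rt
Reagents that add atoms: tert-butyldimethylsilyl chloride, CC(C)(C)[Si](C)(C)Cl
Why: Silylation of a primary alcohol; the TBS ether removes the acidic proton before the lithiation and the Lewis acid steps, and falls with the TIPS groups at the end.

Step 10
Reactants: 11 (2R,3R)-5-bromo-3-(TBS-oxymethyl)-7-methoxy-2-Ar-2,3-dihydrobenzofuran
Product: 13 (2R,3R)-3-(TBS-oxymethyl)-7-methoxy-2-Ar-2,3-dihydrobenzofuran-5-carbaldehyde, via 5-lithio-dihydrobenzofuran 12 (not isolated)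
Conditions: t-BuLi (2.1 equiv), THF, −78 °C; then DMF, −78 to 0 °C; H2O
Reagents that add atoms: N,N-dimethylformamide, CN(C)C=O
Why: Bromine–lithium exchange followed by Bouveault formylation; the exchange at −78 °C is much faster than deprotonation at C2', the silyl ethers are inert, and no stereocentre is involved.

Step 11
Reactants: 14 4-bromo-2-methoxyphenol
Product: 15 (4-bromo-2-methoxyphenoxy)triisopropylsilane
Conditions: i-Pr3SiCl, imidazole, DMF, rt
Reagents that add atoms: triisopropylsilyl chloride, CC(C)[Si](Cl)(C(C)C)C(C)C
Why: Silylation of a phenol, with the same protecting group as on the other phenol so that one final deprotection is enough.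

Step 12
Reactants: 15 (4-bromo-2-methoxyphenoxy)triisopropylsilane; 16 methyl (2S)-oxirane-2-carboxylate
Product: 18 methyl (2S)-2-hydroxy-3-Ar-propanoate, via arylmagnesium bromide 17 (not isolated)
Conditions: Mg, THF, reflux; then CuI (copper monoiodide, 10 mol %), 16, THF, −40 to −20 °C; H2O
Reagents that add atoms: none
Why: Grignard formation and copper-catalysed SN2 opening of a glycidic ester at its unsubstituted carbon; the arylcopper species attacks the epoxide faster than the ester at low temperature, and the C2–O bond of 16 is untouched, so the S configuration is carried over.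

Step 13
Reactants: 18 methyl (2S)-2-hydroxy-3-Ar-propanoate
Product: 19 (2S)-2-hydroxy-3-Ar-propanoic acid
Conditions: LiOH·H2O, THF/H2O, 0 °C; then 1 M HCl to pH 3
Reagents that add atoms: lithium hydroxide, [Li+].[OH-]
Why: Saponification; an α-hydroxy methyl ester hydrolyses quickly at 0 °C, whereas the hindered TIPS aryl ether reacts with hydroxide much more slowly, and the stereocentre is not enolised under these conditions.

Step 14
Reactants: 19 (2S)-2-hydroxy-3-Ar-propanoic acid; 13 (2R,3R)-3-(TBS-oxymethyl)-7-methoxy-2-Ar-2,3-dihydrobenzofuran-5-carbaldehyde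
Product: 21 (2S,5S)-2-DBF-5-(ArCH2)-1,3-dioxolan-4-one (2,5-cis), via bis(trimethylsilyl) derivative 20 (not isolated)
Conditions: (Me3Si)2NH, cat. Me3SiCl, THF, 50 °C, evaporate; then 13, Me3SiOTf (0.2 equiv), CH2Cl2, −78 °C; pyridine
Reagents that add atoms: none
Why: Silyl triflate-catalysed acetalisation of an aldehyde with a bis-silylated hydroxy acid, driven by formation of hexamethyldisiloxane; at −78 °C the cis dioxolanone is the kinetic product, the C5 centre of 19 controlling the acetal carbon. The low temperature and catalytic acid protect the C2'–O1' bond.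

Step 15
Reactants: 21 (2S,5S)-2-DBF-5-(ArCH2)-1,3-dioxolan-4-one
Product: 22 (2S,5S)-2-DBF-5-(ArCH2)-4-methylidene-1,3-dioxolane
Conditions: Cp2TiMe2 (2.5 equiv), toluene, 65 °C, dark
Reagents that add atoms: dimethyltitanocene, C[Ti](C)(C1C=CC=C1)C1C=CC=C1
Why: Petasis methylenation of a lactone carbonyl through the titanocene methylidene; the reagent is non-basic and non-acidic, so the acetal, the silyl ethers and both stereocentres of the dioxolane survive.

Step 16
Reactants: 22 (2S,5S)-2-DBF-5-(ArCH2)-4-methylidene-1,3-dioxolane
Product: 23 (2S,5S)-2-DBF-5-(ArCH2)-oxolan-4-one (2,5-cis)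
Conditions: Me2AlCl (1.5 equiv), CH2Cl2, −78 °C; aq. NaHCO3
Reagents that add atoms: none
Why: Petasis–Ferrier rearrangement: the aluminium reagent binds the enol oxygen and breaks the acetal C–O bond to an oxocarbenium ion stabilised by the DBF arene and an aluminium enolate, whose carbon closes the C2–C3 bond. C2 becomes planar and is reset cis to the untouched C5 centre through an envelope transition state with both substituents pseudo-equatorial, and the chloride-bearing aluminium leaves the ketone unreduced.

Step 17
Reactants: 23 (2S,5S)-2-DBF-5-(ArCH2)-oxolan-4-one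
Product: 25 (2S,3R,5S)-2-DBF-3-(hydroxymethyl)-5-(ArCH2)-oxolan-4-one (2,3-trans and 2,5-cis), via lithium enolate 24 (not isolated)
Conditions: LiN(i-Pr)2 (1.1 equiv), THF, −78 °C; then HCHO (gas, from cracked paraformaldehyde), −78 °C; AcOH at −78 °C
Reagents that add atoms: formaldehyde, C=O
Why: Kinetic enolate formation and aldol addition to formaldehyde; the amide base removes a proton from the C3 methylene and not the oxygen-bearing C5 methine, and ring opening of the enolate by loss of O1 would be a reverse 5-endo process with poor orbital overlap. Formaldehyde approaches anti to the adjacent C2 aryl group, which sets C3 trans; the descriptor is R here only because the ketone outranks C2.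

Step 18
Reactants: 25 (2S,3R,5S)-2-DBF-3-(hydroxymethyl)-5-(ArCH2)-oxolan-4-one
Product: 26 (2S,3S,4S,5S)-2-DBF-3-(hydroxymethyl)-5-(ArCH2)-oxolan-4-ol
Conditions: Me4NBH(OAc)3, MeCN/AcOH (1:1), −30 °C
Reagents that add atoms: none
Why: Evans–Saksena directed reduction of a β-hydroxy ketone; the primary hydroxyl exchanges onto boron and the hydride is delivered internally through a six-membered transition state to the face of C4 that carries the C3 arm. The new hydroxyl is therefore trans to the hydroxymethyl group and cis to the C5 benzyl group, and the reagent does not reduce the ketone without this delivery.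

Step 19
Reactants: 26 (2S,3S,4S,5S)-2-DBF-3-(hydroxymethyl)-5-(ArCH2)-oxolan-4-ol
Product: 27 (2S,3S,4S,5S)-2-[(2R,3R)-2-(4-hydroxy-3-methoxyphenyl)-3-(hydroxymethyl)-7-methoxy-2,3-dihydrobenzofuran-5-yl]-5-(4-hydroxy-3-methoxybenzyl)-3-(hydroxymethyl)oxolan-4-ol
Conditions: Bu4NF/AcOH (1:1, excess), THF, 0 °C to rt
Reagents that add atoms: none
Why: Fluoride desilylation of two aryl TIPS ethers and one primary TBS ether in one operation; the acetic acid buffer keeps the liberated phenols protonated, so that neither para-hydroxybenzylic ether (C2'–O1', C2–O1) opens through a quinone methide and no centre is epimerised.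

## Compound list

1 | vanillin (4-hydroxy-3-methoxybenzaldehyde) | COc1cc(C=O)ccc1O | starting material
2 | 3-methoxy-4-(triisopropylsilyloxy)benzaldehyde | COc1cc(C=O)ccc1O[Si](C(C)C)(C(C)C)C(C)C | intermediate
3 | [3-methoxy-4-(triisopropylsilyloxy)phenyl]methanol | COc1cc(CO)ccc1O[Si](C(C)C)(C(C)C)C(C)C | intermediate
4 | 5-bromo-2-hydroxy-3-methoxybenzaldehyde | COc1cc(Br)cc(C=O)c1O | starting material
5 | 5-bromo-3-methoxy-2-[3-methoxy-4-(triisopropylsilyloxy)benzyloxy]benzaldehyde | COc1cc(Br)cc(C=O)c1OCc1ccc(O[Si](C(C)C)(C(C)C)C(C)C)c(OC)c1 | intermediate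
6 | 5-bromo-1-methoxy-3-(2-methoxyethenyl)-2-[3-methoxy-4-(triisopropylsilyloxy)benzyloxy]benzene, E/Z mixture | COC=Cc1cc(Br)cc(OC)c1OCc1ccc(O[Si](C(C)C)(C(C)C)C(C)C)c(OC)c1 | intermediate
7 | methyl 2-[5-bromo-3-methoxy-2-(3-methoxy-4-triisopropylsilyloxybenzyloxy)phenyl]acetate | COC(=O)Cc1cc(Br)cc(OC)c1OCc1ccc(O[Si](C(C)C)(C(C)C)C(C)C)c(OC)c1 | intermediate
8 | methyl 2-diazo-2-[5-bromo-3-methoxy-2-(3-methoxy-4-triisopropylsilyloxybenzyloxy)phenyl]acetate | COC(=O)C(=[N+]=[N-])c1cc(Br)cc(OC)c1OCc1ccc(O[Si](C(C)C)(C(C)C)C(C)C)c(OC)c1 | intermediate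
9 | methyl (2R,3S)-5-bromo-7-methoxy-2-[3-methoxy-4-(triisopropylsilyloxy)phenyl]-2,3-dihydrobenzofuran-3-carboxylate, 2,3-cis | Brc1cc(OC)c2c(c1)[C@H](C(=O)OC)[C@H](c1ccc(O[Si](C(C)C)(C(C)C)C(C)C)c(OC)c1)O2 | intermediate
10 | [(2R,3R)-5-bromo-7-methoxy-2-[3-methoxy-4-(triisopropylsilyloxy)phenyl]-2,3-dihydrobenzofuran-3-yl]methanol, 2,3-cis | Brc1cc(OC)c2c(c1)[C@H](CO)[C@H](c1ccc(O[Si](C(C)C)(C(C)C)C(C)C)c(OC)c1)O2 | intermediate
11 | (2R,3R)-5-bromo-3-(tert-butyldimethylsilyloxymethyl)-7-methoxy-2-[3-methoxy-4-(triisopropylsilyloxy)phenyl]-2,3-dihydrobenzofuran | Brc1cc(OC)c2c(c1)[C@H](CO[Si](C)(C)C(C)(C)C)[C@H](c1ccc(O[Si](C(C)C)(C(C)C)C(C)C)c(OC)c1)O2 | intermediate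
12 | 5-lithio analogue of 11, formed in the flask | [Li]c1cc(OC)c2c(c1)[C@H](CO[Si](C)(C)C(C)(C)C)[C@H](c1ccc(O[Si](C(C)C)(C(C)C)C(C)C)c(OC)c1)O2 | intermediate
13 | (2R,3R)-3-(tert-butyldimethylsilyloxymethyl)-7-methoxy-2-[3-methoxy-4-(triisopropylsilyloxy)phenyl]-2,3-dihydrobenzofuran-5-carbaldehyde | O=Cc1cc(OC)c2c(c1)[C@H](CO[Si](C)(C)C(C)(C)C)[C@H](c1ccc(O[Si](C(C)C)(C(C)C)C(C)C)c(OC)c1)O2 | intermediate
14 | 4-bromo-2-methoxyphenol | COc1cc(Br)ccc1O | starting material
15 | (4-bromo-2-methoxyphenoxy)triisopropylsilane | COc1cc(Br)ccc1O[Si](C(C)C)(C(C)C)C(C)C | intermediate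
16 | methyl (2S)-oxirane-2-carboxylate, methyl (S)-glycidate | COC(=O)[C@@H]1CO1 | starting material
17 | [3-methoxy-4-(triisopropylsilyloxy)phenyl]magnesium bromide, formed in the flask | COc1cc([Mg]Br)ccc1O[Si](C(C)C)(C(C)C)C(C)C | intermediate
18 | methyl (2S)-2-hydroxy-3-[3-methoxy-4-(triisopropylsilyloxy)phenyl]propanoate | COC(=O)[C@@H](O)Cc1ccc(O[Si](C(C)C)(C(C)C)C(C)C)c(OC)c1 | intermediate
19 | (2S)-2-hydroxy-3-[3-methoxy-4-(triisopropylsilyloxy)phenyl]propanoic acid | OC(=O)[C@@H](O)Cc1ccc(O[Si](C(C)C)(C(C)C)C(C)C)c(OC)c1 | intermediate
20 | trimethylsilyl (2S)-3-[3-methoxy-4-(triisopropylsilyloxy)phenyl]-2-(trimethylsilyloxy)propanoate, formed in the flask | C[Si](C)(C)OC(=O)[C@@H](O[Si](C)(C)C)Cc1ccc(O[Si](C(C)C)(C(C)C)C(C)C)c(OC)c1 | intermediate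
21 | (2S,5S)-2-DBF-5-[3-methoxy-4-(triisopropylsilyloxy)benzyl]-1,3-dioxolan-4-one, 2,5-cis | O=C1O[C@@H](c2cc(OC)c3c(c2)[C@H](CO[Si](C)(C)C(C)(C)C)[C@H](c2ccc(O[Si](C(C)C)(C(C)C)C(C)C)c(OC)c2)O3)O[C@H]1Cc1ccc(O[Si](C(C)C)(C(C)C)C(C)C)c(OC)c1 | intermediate
22 | (2S,5S)-2-DBF-5-[3-methoxy-4-(triisopropylsilyloxy)benzyl]-4-methylidene-1,3-dioxolane, 2,5-cis | C=C1O[C@@H](c2cc(OC)c3c(c2)[C@H](CO[Si](C)(C)C(C)(C)C)[C@H](c2ccc(O[Si](C(C)C)(C(C)C)C(C)C)c(OC)c2)O3)O[C@H]1Cc1ccc(O[Si](C(C)C)(C(C)C)C(C)C)c(OC)c1 | intermediate
23 | (2S,5S)-2-DBF-5-[3-methoxy-4-(triisopropylsilyloxy)benzyl]oxolan-4-one, 2,5-cis | COc1cc(C[C@@H]2O[C@H](c3cc(OC)c4c(c3)[C@H](CO[Si](C)(C)C(C)(C)C)[C@H](c5ccc(O[Si](C(C)C)(C(C)C)C(C)C)c(OC)c5)O4)CC2=O)ccc1O[Si](C(C)C)(C(C)C)C(C)C | intermediate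
24 | lithium C3–C4 enolate of 23, formed in the flask | COc1cc(C[C@@H]2O[C@H](c3cc(OC)c4c(c3)[C@H](CO[Si](C)(C)C(C)(C)C)[C@H](c5ccc(O[Si](C(C)C)(C(C)C)C(C)C)c(OC)c5)O4)C=C2O[Li])ccc1O[Si](C(C)C)(C(C)C)C(C)C | intermediate
25 | (2S,3R,5S)-2-DBF-3-(hydroxymethyl)-5-[3-methoxy-4-(triisopropylsilyloxy)benzyl]oxolan-4-one, 2,3-trans-2,5-cis | COc1cc(C[C@@H]2O[C@H](c3cc(OC)c4c(c3)[C@H](CO[Si](C)(C)C(C)(C)C)[C@H](c5ccc(O[Si](C(C)C)(C(C)C)C(C)C)c(OC)c5)O4)[C@@H](CO)C2=O)ccc1O[Si](C(C)C)(C(C)C)C(C)C | intermediate
26 | (2S,3S,4S,5S)-2-DBF-3-(hydroxymethyl)-5-[3-methoxy-4-(triisopropylsilyloxy)benzyl]oxolan-4-ol | COc1cc(C[C@@H]2O[C@H](c3cc(OC)c4c(c3)[C@H](CO[Si](C)(C)C(C)(C)C)[C@H](c5ccc(O[Si](C(C)C)(C(C)C)C(C)C)c(OC)c5)O4)[C@@H](CO)[C@@H]2O)ccc1O[Si](C(C)C)(C(C)C)C(C)C | intermediate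
27 | CNP0179668.1, (2S,3S,4S,5S)-2-[(2R,3R)-2-(4-hydroxy-3-methoxyphenyl)-3-(hydroxymethyl)-7-methoxy-2,3-dihydrobenzofuran-5-yl]-5-(4-hydroxy-3-methoxybenzyl)-3-(hydroxymethyl)oxolan-4-ol | COc1cc(C[C@@H]2O[C@H](c3cc(OC)c4c(c3)[C@H](CO)[C@H](c3ccc(O)c(OC)c3)O4)[C@@H](CO)[C@@H]2O)ccc1O | target

## Step count and risks

Total: 19 steps. Longest linear sequence: 16 steps (steps 1–10 and 14–19, from 1). Steps 11–13 form the side branch that supplies 19.

**Step 7 (key step).** The benzylic C–H bond is very electron-rich, so the insertion may lose concertedness: hydride transfer to the carbene followed by ion-pair collapse would erode both the cis preference and the enantioselectivity. Carbene dimerisation and epimerisation of the cis ester during handling are further concerns.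
Fallback, a resolution in place of catalyst control, from 8 back to 10: the insertion is run with the achiral Rh2(O2CCPh3)4, dirhodium tetrakis(triphenylacetate), which should give the cis ester as a racemate, that is 9 together with its mirror image, methyl (2S,3R)-5-bromo-7-methoxy-2-Ar-2,3-dihydrobenzofuran-3-carboxylate F1. Cold i-Bu2AlH reduction gives 10 together with its mirror image, the (2S,3S) alcohol F2. Esterification of the mixture with (S)-2-methoxy-2-phenylacetic acid (DCC, DMAP) gives two diastereomers, the (S)-2-methoxy-2-phenylacetate of 10 F3 and the (S)-2-methoxy-2-phenylacetate of the mirror-image alcohol F4, which are separated by chromatography or crystallisation. Reductive cleavage of the first with i-Bu2AlH at −78 °C returns 10.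

**Step 5.** The chromate may cleave the enol ether double bond oxidatively, or oxidise the electron-rich benzylic ether, instead of oxidising the hemiacetal chromate ester; the acidic reagent may also cause loss of the benzyl ether.
Fallback, a stepwise homologation, from 6 back to 7: Hg(OAc)2 in aqueous THF followed by KI hydrolyses the enol ether under neutral conditions to 2-[5-bromo-3-methoxy-2-(ArCH2O)phenyl]acetaldehyde F5. Pinnick oxidation (NaClO2, NaH2PO4, 2-methyl-2-butene) gives 2-[5-bromo-3-methoxy-2-(ArCH2O)phenyl]acetic acid F6, and Me3SiCHN2 in toluene/MeOH gives 7.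

**Step 16.** The Lewis acid may ionise the second benzylic ether, C2'–O1', which would epimerise ring B. Alternatively the oxocarbenium–enolate pair may fail to recombine through carbon, since the closure is stereoelectronically awkward, and fragment on work-up.
Fallback, rearrangement with immediate reduction and later re-oxidation, from 22 back to 23: i-Bu3Al in CH2Cl2/hexane at −78 °C to rt effects the same C2–C3 bond formation but reduces the ketone as soon as it forms, so no enolisable ketone remains in the Lewis-acidic medium. The product is (2S,5S)-2-DBF-5-(ArCH2)-oxolan-4-ol F7, as one or both C4 epimers, and Dess–Martin periodinane with NaHCO3 oxidises it to 23.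

**Step 17.** Proton exchange between the enolate and the aldolate may scramble the regiochemistry and epimerise C5; a second hydroxymethylation, dehydration to the exocyclic enone, or retro-aldol on warming may also occur.
Fallback, a Lewis-acid-catalysed aldol of an isolated enol silane, from 23 back to 25: LiN(i-Pr)2 and Me3SiCl at −78 °C give the C3–C4 trimethylsilyl enol ether of 23 F8. An aqueous Mukaiyama aldol with formalin and Yb(OTf)3, ytterbium tris(trifluoromethanesulfonate), in THF/H2O at rt then gives 25 without any basic enolate being exposed to the product.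

**Step 18.** Hydride may be delivered externally, or the boron-bound arm may discriminate poorly between the two faces of C4, giving the C4 epimer.
Fallback, a purely intramolecular hydride shift, from 25 back to 26: an Evans–Tishchenko reduction with SmI2 (samarium diiodide, catalytic) and acetaldehyde in THF at −10 °C transfers hydride from the hemiacetal formed on the primary hydroxyl to the same face of C4. The product is the 3-(acetoxymethyl)oxolan-4-ol F9, and i-Bu2AlH at −78 °C removes the acetate to give 26.

## Further compounds

F1 | step 7 | methyl (2S,3R)-5-bromo-7-methoxy-2-[3-methoxy-4-(triisopropylsilyloxy)phenyl]-2,3-dihydrobenzofuran-3-carboxylate, mirror image of 9 | Brc1cc(OC)c2c(c1)[C@@H](C(=O)OC)[C@@H](c1ccc(O[Si](C(C)C)(C(C)C)C(C)C)c(OC)c1)O2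
F2 | step 7 | [(2S,3S)-5-bromo-7-methoxy-2-[3-methoxy-4-(triisopropylsilyloxy)phenyl]-2,3-dihydrobenzofuran-3-yl]methanol, mirror image of 10 | Brc1cc(OC)c2c(c1)[C@@H](CO)[C@@H](c1ccc(O[Si](C(C)C)(C(C)C)C(C)C)c(OC)c1)O2
F3 | step 7 | (S)-2-methoxy-2-phenylacetate of 10 | Brc1cc(OC)c2c(c1)[C@H](COC(=O)[C@@H](OC)c1ccccc1)[C@H](c1ccc(O[Si](C(C)C)(C(C)C)C(C)C)c(OC)c1)O2
F4 | step 7 | (S)-2-methoxy-2-phenylacetate of the mirror-image alcohol F2 | Brc1cc(OC)c2c(c1)[C@@H](COC(=O)[C@@H](OC)c1ccccc1)[C@@H](c1ccc(O[Si](C(C)C)(C(C)C)C(C)C)c(OC)c1)O2
F5 | step 5 | 2-[5-bromo-3-methoxy-2-(3-methoxy-4-triisopropylsilyloxybenzyloxy)phenyl]acetaldehyde | O=CCc1cc(Br)cc(OC)c1OCc1ccc(O[Si](C(C)C)(C(C)C)C(C)C)c(OC)c1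
F6 | step 5 | 2-[5-bromo-3-methoxy-2-(3-methoxy-4-triisopropylsilyloxybenzyloxy)phenyl]acetic acid | OC(=O)Cc1cc(Br)cc(OC)c1OCc1ccc(O[Si](C(C)C)(C(C)C)C(C)C)c(OC)c1
F7 | step 16 | (2S,5S)-2-DBF-5-[3-methoxy-4-(triisopropylsilyloxy)benzyl]oxolan-4-ol, C4 epimers | COc1cc(C[C@@H]2O[C@H](c3cc(OC)c4c(c3)[C@H](CO[Si](C)(C)C(C)(C)C)[C@H](c5ccc(O[Si](C(C)C)(C(C)C)C(C)C)c(OC)c5)O4)CC2O)ccc1O[Si](C(C)C)(C(C)C)C(C)C
F8 | step 17 | C3–C4 trimethylsilyl enol ether of 23 | COc1cc(C[C@@H]2O[C@H](c3cc(OC)c4c(c3)[C@H](CO[Si](C)(C)C(C)(C)C)[C@H](c5ccc(O[Si](C(C)C)(C(C)C)C(C)C)c(OC)c5)O4)C=C2O[Si](C)(C)C)ccc1O[Si](C(C)C)(C(C)C)C(C)C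
F9 | step 18 | (2S,3S,4S,5S)-3-(acetoxymethyl)-2-DBF-5-[3-methoxy-4-(triisopropylsilyloxy)benzyl]oxolan-4-ol | COc1cc(C[C@@H]2O[C@H](c3cc(OC)c4c(c3)[C@H](CO[Si](C)(C)C(C)(C)C)[C@H](c5ccc(O[Si](C(C)C)(C(C)C)C(C)C)c(OC)c5)O4)[C@@H](COC(C)=O)[C@@H]2O)ccc1O[Si](C(C)C)(C(C)C)C(C)C
A1 | alternative 1 | 2,5-cis 2-DBF-5-[3-methoxy-4-(triisopropylsilyloxy)benzyl]oxolan-4-one, identical with 23 | COc1cc(C[C@@H]2O[C@H](c3cc(OC)c4c(c3)[C@H](CO[Si](C)(C)C(C)(C)C)[C@H](c5ccc(O[Si](C(C)C)(C(C)C)C(C)C)c(OC)c5)O4)CC2=O)ccc1O[Si](C(C)C)(C(C)C)C(C)C
A2 | alternative 2 | 2-DBF-5-(iodomethyl)-3-(tert-butyldimethylsilyloxymethyl)oxolan-4-ol, configured as the target at C2–C5 | IC[C@@H]2O[C@H](c3cc(OC)c4c(c3)[C@H](CO[Si](C)(C)C(C)(C)C)[C@H](c5ccc(O[Si](C(C)C)(C(C)C)C(C)C)c(OC)c5)O4)[C@@H](CO[Si](C)(C)C(C)(C)C)[C@@H]2O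
A3 | alternative 2 | 1-DBF-2-(tert-butyldimethylsilyloxymethyl)pent-4-ene-1,3-diol, configured as the target at the future C2, C3 and C4 | C=C[C@@H](O)[C@H](CO[Si](C)(C)C(C)(C)C)[C@H](O)c1cc(OC)c2c(c1)[C@H](CO[Si](C)(C)C(C)(C)C)[C@H](c1ccc(O[Si](C(C)C)(C(C)C)C(C)C)c(OC)c1)O2
A4 | alternative 3 | 2,3-trans-2,5-cis 2-DBF-3-(tert-butyldimethylsilyloxymethyl)-5-[3-methoxy-4-(triisopropylsilyloxy)benzyl]oxolan-4-one | COc1cc(C[C@@H]2O[C@H](c3cc(OC)c4c(c3)[C@H](CO[Si](C)(C)C(C)(C)C)[C@H](c5ccc(O[Si](C(C)C)(C(C)C)C(C)C)c(OC)c5)O4)[C@@H](CO[Si](C)(C)C(C)(C)C)C2=O)ccc1O[Si](C(C)C)(C(C)C)C(C)C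
A5 | alternative 3 | 1-diazo-4-DBF-4-[3-methoxy-4-(triisopropylsilyloxy)benzyloxy]-3-(tert-butyldimethylsilyloxymethyl)butan-2-one, configured as the target at the future C2 and C3 | [N-]=[N+]=CC(=O)[C@H](CO[Si](C)(C)C(C)(C)C)[C@@H](c1cc(OC)c2c(c1)[C@H](CO[Si](C)(C)C(C)(C)C)[C@H](c1ccc(O[Si](C(C)C)(C(C)C)C(C)C)c(OC)c1)O2)OCc1ccc(O[Si](C(C)C)(C(C)C)C(C)C)c(OC)c1
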